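**Retrosynthetic overview**

1. The target comes from its pentadeca-O-benzyl ether by global hydrogenolysis.
2. Both tetrahydrofurans are cut at once, following the presumed biosynthesis (radical α–α′, i.e. 8–8′, union of two chalcone-level C6–C3–C6 units, then O-cyclisation). Cutting C3–C4 and O1–C5 of each ring leads to a flavan-bound bis(enol silane) and two molecules of an enantiopure chalcone epoxide; C5–H comes from hydride reduction of the cyclic ketal.
3. The flavan-bound bis(dihydrochalcone) comes from afzelechin and two isoliquiritigenin units by catalyst-controlled Friedel–Crafts conjugate addition at C6 and C8 of ring A, which sets both exocyclic CH centres; its nine phenols are then benzylated in two stages.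
4. The epoxide comes from tri-O-benzylisoliquiritigenin, made from a protected acetophenone and aldehyde.
5. Ring order: the chroman ring arrives with afzelechin; the two tetrahydrofuran rings are formed last and simultaneously.

Assumption: (+)-afzelechin 1 and isoliquiritigenin 2 are bought as commercial flavonoids (1 is sold as an isolated natural product and is the costliest input); tetrahydrofuran atoms are numbered O1, C2 (4-oxyphenyl), C3 (aroyl), C4 (bears the exocyclic CH), C5 (2,4-dioxyphenyl); the target is flavan 2R,3S, both exocyclic CH 1S, both tetrahydrofurans 2S,3S,4S,5R (2,3-trans, 3,4-trans, 4,5-cis).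

**Step 1**
Reactants: 1 (+)-afzelechin; 2 isoliquiritigenin (2.5 equiv)
Product: 3 (2R,3S)-6,8-bis[(1S)-3-(2,4-dihydroxyphenyl)-1-(4-hydroxyphenyl)-3-oxopropyl]-2-(4-hydroxyphenyl)chromane-3,5,7-triol
Conditions: Sc(OTf)3 (10 mol %), Feng N,N′-dioxide ligand PiPr2 (12 mol %, enantiomer giving the 1S exocyclic centres), 4 Å MS, THF, 0 °C
Reagents that add atoms: none
Why: Proposed new method: Sc(OTf)3 held in the chiral N,N′-dioxide pocket is chelated by the 2′-phenoxide/carbonyl pair of 2, which lowers the enone LUMO and leaves the Si face of Cβ open, so ring A of 1 adds through C6 and C8 (its only strongly nucleophilic carbons) in a catalyst-controlled Friedel–Crafts conjugate addition that sets both exocyclic centres as S (all stereoisomers are diastereomers and separable); closest known reaction type: Sc(OTf)3/N,N′-dioxide-catalysed asymmetric Friedel–Crafts additions of indoles and phenols to chalcones.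

**Step 2**
Reactants: 3 bis-adduct
Product: 4 penta-O-benzyl ether of 3 (4-OH of both aroyl rings, both arm 4-hydroxyphenyl groups and ring B 4′-OH benzylated; both chelated 2-OH groups, ring A 5-OH and 7-OH and the 3-OH free)
Conditions: BnBr (5.3 equiv), K2CO3 (6 equiv), acetone, 45 °C
Reagents that add atoms: benzyl bromide, BrCc1ccccc1
Why: Chemoselective Williamson etherification in which the five unhindered, non-chelated phenols react under mild carbonate conditions, while the 2-OH of each aroyl ring is held in a hydrogen bond to its carbonyl and the ring A hydroxyls are each flanked by two ortho substituents (any material benzylated further converges on 5 in step 3); no stereocentre is touched.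

**Step 3**
Reactants: 4 penta-O-benzyl ether
Product: 5 nona-O-benzyl ether of 3 (all nine phenols benzylated, 3-OH free)
Conditions: BnBr (6 equiv), Cs2CO3 (6 equiv), Bu4NI (cat.), DMF, 60 °C
Reagents that add atoms: benzyl bromide, BrCc1ccccc1
Why: Williamson etherification under forcing caesium phenoxide conditions benzylates the four remaining phenols (the two chelated 2-OH groups and the two hindered ring A hydroxyls), drains any ring A hemiketal to the open keto form, leaves the secondary 3-OH and the ketone α-CH2 alone and touches no stereocentre.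

**Step 4**
Reactants: 5 nona-O-benzyl bis-ketone
Product: 6 bis[(Z)-trimethylsilyl enol ether] of 5 carrying a 3-O-trimethylsilyl ether
Conditions: TMSOTf (4 equiv), Et3N (6 equiv), CH2Cl2, 0 °C; used crude
Reagents that add atoms: trimethylsilyl trifluoromethanesulfonate, C[Si](C)(C)OS(=O)(=O)C(F)(F)F
Why: Soft enolisation (silyl triflate/amine) of the two aryl ketones gives the thermodynamic Z-enol silanes at the only enolisable position and silylates the 3-OH, with the exocyclic centres untouched.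

**Step 5**
Reactants: 7 1-[2,4-bis(benzyloxy)phenyl]ethan-1-one; 8 4-(benzyloxy)benzaldehyde
Product: 9 (E)-1-[2,4-bis(benzyloxy)phenyl]-3-[4-(benzyloxy)phenyl]prop-2-en-1-one
Conditions: KOH, EtOH/THF, rt
Reagents that add atoms: none
Why: Claisen–Schmidt aldol condensation gives the E-enone under thermodynamic control; no stereocentre is formed.

**Step 6**
Reactants: 9 tri-O-benzylisoliquiritigenin
Product: 10 [2,4-bis(benzyloxy)phenyl]{(2S,3R)-3-[4-(benzyloxy)phenyl]oxiran-2-yl}methanone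
Conditions: poly-D-leucine, urea–H2O2, DBU, THF, rt
Reagents that add atoms: urea–hydrogen peroxide, NC(N)=O.OO
Why: Juliá–Colonna epoxidation (hydroperoxide conjugate addition/ring closure inside the helical polypeptide) gives the trans-(2S,3R) epoxide with poly-D-leucine (the L-polymer gives 2R,3S), and the benzylated 2′-oxygen blocks Algar–Flynn–Oyamada cyclisation.

**Step 7**
Reactants: 6 bis(enol silane); 10 epoxy ketone (3 equiv)
Product: 12 pentadeca-O-benzyl ether of the target (3-OH free), via bis(cyclic trimethylsilyl ketal) 11 (not isolated)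
Conditions: a) 10-phenylphenothiazine (5 mol %), 390 nm LEDs, MeCN/CH2Cl2, rt; b) Et3SiH, BF3·OEt2, CH2Cl2, −78 °C, MeOH quench; c) DBU (0.2 equiv), CH2Cl2, rt
Reagents that add atoms: none
Why: Proposed new method: a redox-neutral radical–polar crossover formal [3+2] that copies the biosynthetic α–α′ radical union and O-cyclisation, in which excited 10-phenylphenothiazine reduces 10, Cα–O cleavage gives a β-alkoxy α-keto radical that adds to the enol silane anti to the flavanyl group in its A(1,3)-minimised conformer (C4 = S), the α-silyloxybenzyl radical is oxidised by the phenothiazine radical cation and the alkoxide closes ketal 11 with C2 retained from the epoxide (S), then BF3·OEt2/Et3SiH reduces the five-membered oxocarbenium ion with hydride entering trans to the C4 substituent (C5 = R, the 4,5-cis outcome known from 2,5-diaryl-tetrahydrofuran lignan syntheses) and DBU equilibrates the ketone α-carbon C3 to the trans,trans arrangement (S); closest known reaction types: photoreductive opening/allylation of α,β-epoxy ketones and photoredox coupling of α-keto radicals with silyl enol ethers to 1,4-dicarbonyls.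

**Step 8**
Reactants: 12 pentadeca-O-benzyl ether
Product: 13 CNP0225367.3 (target)
Conditions: H2 (1 atm), Pd(OH)2/C, THF/MeOH, rt
Reagents that add atoms: none
Why: Neutral hydrogenolysis of the fifteen aryl benzyl ethers at room temperature leaves the hydrogen-bonded aryl ketones and the ring ethers in place, and no stereocentre is touched.

**Compound list**

1 | (+)-afzelechin, (2R,3S)-2-(4-hydroxyphenyl)chromane-3,5,7-triol | Oc1cc(O)c2c(c1)O[C@H](c1ccc(O)cc1)[C@@H](O)C2 | starting material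

2 | isoliquiritigenin, (E)-1-(2,4-dihydroxyphenyl)-3-(4-hydroxyphenyl)prop-2-en-1-one | O=C(/C=C/c1ccc(O)cc1)c1ccc(O)cc1O | starting material

3 | (2R,3S)-6,8-bis[(1S)-3-(2,4-dihydroxyphenyl)-1-(4-hydroxyphenyl)-3-oxopropyl]-2-(4-hydroxyphenyl)chromane-3,5,7-triol | O=C(c1ccc(O)cc1O)C[C@@H](c2ccc(O)cc2)c2c(O)c3c(c([C@H](c4ccc(O)cc4)CC(=O)c4ccc(O)cc4O)c2O)O[C@H](c2ccc(O)cc2)[C@@H](O)C3 | intermediate

4 | penta-O-benzyl ether of 3: (2R,3S)-2-[4-(benzyloxy)phenyl]-6,8-bis{(1S)-3-[4-(benzyloxy)-2-hydroxyphenyl]-1-[4-(benzyloxy)phenyl]-3-oxopropyl}chromane-3,5,7-triol | O=C(c1ccc(OCc6ccccc6)cc1O)C[C@@H](c2ccc(OCc6ccccc6)cc2)c2c(O)c3c(c([C@H](c4ccc(OCc6ccccc6)cc4)CC(=O)c4ccc(OCc6ccccc6)cc4O)c2O)O[C@H](c2ccc(OCc6ccccc6)cc2)[C@@H](O)C3 | intermediate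

5 | nona-O-benzyl ether of 3: (2R,3S)-5,7-bis(benzyloxy)-2-[4-(benzyloxy)phenyl]-6,8-bis{(1S)-3-[2,4-bis(benzyloxy)phenyl]-1-[4-(benzyloxy)phenyl]-3-oxopropyl}chroman-3-ol | O=C(c1ccc(OCc6ccccc6)cc1OCc6ccccc6)C[C@@H](c2ccc(OCc6ccccc6)cc2)c2c(OCc6ccccc6)c3c(c([C@H](c4ccc(OCc6ccccc6)cc4)CC(=O)c4ccc(OCc6ccccc6)cc4OCc6ccccc6)c2OCc6ccccc6)O[C@H](c2ccc(OCc6ccccc6)cc2)[C@@H](O)C3 | intermediate

6 | bis(enol silane) of 5: both arms are (1S,2Z)-3-[2,4-bis(benzyloxy)phenyl]-1-[4-(benzyloxy)phenyl]-3-(trimethylsilyloxy)prop-2-en-1-yl at C6 and C8, with 3-O-trimethylsilyl on the (2R,3S)-chroman | C[Si](C)(C)O/C(c1ccc(OCc6ccccc6)cc1OCc6ccccc6)=C\[C@@H](c2ccc(OCc6ccccc6)cc2)c2c(OCc6ccccc6)c3c(c([C@H](c4ccc(OCc6ccccc6)cc4)/C=C(\O[Si](C)(C)C)c4ccc(OCc6ccccc6)cc4OCc6ccccc6)c2OCc6ccccc6)O[C@H](c2ccc(OCc6ccccc6)cc2)[C@@H](O[Si](C)(C)C)C3 | intermediate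

7 | 1-[2,4-bis(benzyloxy)phenyl]ethan-1-one | CC(=O)c1ccc(OCc2ccccc2)cc1OCc1ccccc1 | starting material

8 | 4-(benzyloxy)benzaldehyde | O=Cc1ccc(OCc2ccccc2)cc1 | starting material

9 | (E)-1-[2,4-bis(benzyloxy)phenyl]-3-[4-(benzyloxy)phenyl]prop-2-en-1-one | O=C(/C=C/c1ccc(OCc2ccccc2)cc1)c1ccc(OCc2ccccc2)cc1OCc1ccccc1 | intermediate

10 | [2,4-bis(benzyloxy)phenyl]{(2S,3R)-3-[4-(benzyloxy)phenyl]oxiran-2-yl}methanone | O=C(c1ccc(OCc2ccccc2)cc1OCc1ccccc1)[C@H]1O[C@@H]1c1ccc(OCc2ccccc2)cc1 | intermediate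

11 | bis(cyclic trimethylsilyl ketal): each arm is (S)-[4-(benzyloxy)phenyl]{(2S,4S)-3-[2,4-bis(benzyloxy)benzoyl]-5-[2,4-bis(benzyloxy)phenyl]-2-[4-(benzyloxy)phenyl]-5-(trimethylsilyloxy)oxolan-4-yl}methyl, as a mixture of C3 epimers and C5 anomers, with 3-O-trimethylsilyl on the chroman | O=C(c1ccc(OCc6ccccc6)cc1OCc6ccccc6)C1[C@H]([C@@H](c2ccc(OCc6ccccc6)cc2)c2c(OCc6ccccc6)c3c(c([C@H](c4ccc(OCc6ccccc6)cc4)[C@H]4C(C(=O)c5ccc(OCc6ccccc6)cc5OCc6ccccc6)[C@@H](c5ccc(OCc6ccccc6)cc5)OC4(O[Si](C)(C)C)c4ccc(OCc6ccccc6)cc4OCc6ccccc6)c2OCc6ccccc6)O[C@H](c2ccc(OCc6ccccc6)cc2)[C@@H](O[Si](C)(C)C)C3)C(O[Si](C)(C)C)(c2ccc(OCc6ccccc6)cc2OCc6ccccc6)O[C@@H]1c1ccc(OCc6ccccc6)cc1 | intermediate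

12 | pentadeca-O-benzyl ether of 13 (every phenol benzylated, 3-OH free; flavan 2R,3S, exocyclic CH 1S, tetrahydrofurans 2S,3S,4S,5R) | O=C(c1ccc(OCc6ccccc6)cc1OCc6ccccc6)[C@H]1[C@H]([C@@H](c2ccc(OCc6ccccc6)cc2)c2c(OCc6ccccc6)c3c(c([C@H](c4ccc(OCc6ccccc6)cc4)[C@H]4[C@H](C(=O)c5ccc(OCc6ccccc6)cc5OCc6ccccc6)[C@@H](c5ccc(OCc6ccccc6)cc5)O[C@H]4c4ccc(OCc6ccccc6)cc4OCc6ccccc6)c2OCc6ccccc6)O[C@H](c2ccc(OCc6ccccc6)cc2)[C@@H](O)C3)[C@H](c2ccc(OCc6ccccc6)cc2OCc6ccccc6)O[C@@H]1c1ccc(OCc6ccccc6)cc1 | intermediate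

13 | CNP0225367.3: (2R,3S)-2-(4-hydroxyphenyl)-6,8-bis{(S)-(4-hydroxyphenyl)[(2S,3S,4S,5R)-3-(2,4-dihydroxybenzoyl)-5-(2,4-dihydroxyphenyl)-2-(4-hydroxyphenyl)oxolan-4-yl]methyl}chromane-3,5,7-triol | O=C(c1ccc(O)cc1O)[C@H]1[C@H]([C@@H](c2ccc(O)cc2)c2c(O)c3c(c([C@H](c4ccc(O)cc4)[C@H]4[C@H](C(=O)c5ccc(O)cc5O)[C@@H](c5ccc(O)cc5)O[C@H]4c4ccc(O)cc4O)c2O)O[C@H](c2ccc(O)cc2)[C@@H](O)C3)[C@H](c2ccc(O)cc2O)O[C@@H]1c1ccc(O)cc1 | target

**Totals and risks**

Total step count: 8. Longest linear sequence: 6 (steps 1, 2, 3, 4, 7, 8).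

The three steps most likely to fail:

Step 1 (two-fold catalytic asymmetric Friedel–Crafts addition of an unprotected flavan-3-ol; facial control and chromene formation are uncertain). Fallback: the aryl–CH bond is built in the opposite polarity. Setting out from 1, the three phenols are benzylated (BnBr, K2CO3, DMF) to 5,7,4′-tri-O-benzylafzelechin F1. This is formylated at both free ring A positions (POCl3, DMF, 70 °C, aqueous NaOAc work-up, then K2CO3/MeOH to cleave any 3-O-formate; Vilsmeier–Haack) to the 6,8-dicarbaldehyde F2. Double Claisen–Schmidt condensation with ketone 7 (KOH, EtOH/THF) gives the bis-enone F3. Hayashi–Miyaura conjugate addition of 4-(benzyloxy)phenylboronic acid (OB(O)c1ccc(OCc2ccccc2)cc1) with [Rh(acac)(C2H4)2] and the BINAP enantiomer that gives the 1S centres (dioxane/H2O, 60 °C) then returns to the route at 5.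

Step 7 (radical addition to a hindered β-substituted enol silane, and control of four centres per ring in one operation). Fallback: the α–α′ bond is made by two-electron enolate chemistry and the oxygen bridge by aldol/hemiketalisation. Setting out from 6, MeLi (THF, 0 °C) liberates the two lithium enolates, which are alkylated with 2-bromo-1-[2,4-bis(benzyloxy)phenyl]ethan-1-one F4 (from 7 with CuBr2, EtOAc, reflux) to the bis(1,4-diketone) F5; the 3-O-trimethylsilyl group is lost on aqueous work-up. Regioselective enolisation of the two less hindered CH2–CO termini with the appropriate enantiomer of Ipc2BCl and Et3N, followed by aldol addition to aldehyde 8, gives the bis(cyclic hemiketal) F6 with C2 set by the boron reagent; C4 equilibrates through the ring-opened ketone. Et3SiH/BF3·OEt2 at −78 °C and DBU as in step 7 then return to the route at 12.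

Step 8 (fifteen benzyl ethers must go without hydrogenolysis of the benzylic ring C–O bonds or the aryl ketones). Fallback: non-reductive Lewis-acid debenzylation, setting out from 12 and arriving directly at 13 with BCl3 and pentamethylbenzene as cation scavenger (CH2Cl2, −78 °C); this fallback makes no new compound (F0).

**Further compounds**

F1 | step 1 | (2R,3S)-5,7-bis(benzyloxy)-2-[4-(benzyloxy)phenyl]chroman-3-ol | O(Cc1ccccc1)c1cc(OCc3ccccc3)c2c(c1)O[C@H](c1ccc(OCc3ccccc3)cc1)[C@@H](O)C2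

F2 | step 1 | (2R,3S)-5,7-bis(benzyloxy)-2-[4-(benzyloxy)phenyl]-3-hydroxychromane-6,8-dicarbaldehyde | O=Cc2c(OCc6ccccc6)c3c(c(C=O)c2OCc6ccccc6)O[C@H](c2ccc(OCc6ccccc6)cc2)[C@@H](O)C3

F3 | step 1 | (2R,3S)-5,7-bis(benzyloxy)-2-[4-(benzyloxy)phenyl]-6,8-bis{(E)-3-[2,4-bis(benzyloxy)phenyl]-3-oxoprop-1-en-1-yl}chroman-3-ol | O=C(/C=C/c2c(OCc6ccccc6)c3c(c(/C=C/C(=O)c4ccc(OCc6ccccc6)cc4OCc6ccccc6)c2OCc6ccccc6)O[C@H](c2ccc(OCc6ccccc6)cc2)[C@@H](O)C3)c1ccc(OCc6ccccc6)cc1OCc6ccccc6

F4 | step 7 | 2-bromo-1-[2,4-bis(benzyloxy)phenyl]ethan-1-one | O=C(CBr)c1ccc(OCc2ccccc2)cc1OCc1ccccc1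

F5 | step 7 | bis(1,4-diketone): 5 carrying a 2-[2,4-bis(benzyloxy)phenyl]-2-oxoethyl group on each ketone α-carbon (α-carbons as epimer mixture) | O=C(c1ccc(OCc6ccccc6)cc1OCc6ccccc6)CC(C(=O)c1ccc(OCc6ccccc6)cc1OCc6ccccc6)[C@@H](c2ccc(OCc6ccccc6)cc2)c2c(OCc6ccccc6)c3c(c([C@H](c4ccc(OCc6ccccc6)cc4)C(CC(=O)c4ccc(OCc6ccccc6)cc4OCc6ccccc6)C(=O)c4ccc(OCc6ccccc6)cc4OCc6ccccc6)c2OCc6ccccc6)O[C@H](c2ccc(OCc6ccccc6)cc2)[C@@H](O)C3

F6 | step 7 | bis(cyclic hemiketal): 12 with OH in place of H at C5 of both tetrahydrofurans (C2 = S, C3/C4/C5 as equilibrating mixture) | O=C(c1ccc(OCc6ccccc6)cc1OCc6ccccc6)C1C([C@@H](c2ccc(OCc6ccccc6)cc2)c2c(OCc6ccccc6)c3c(c([C@H](c4ccc(OCc6ccccc6)cc4)C4C(C(=O)c5ccc(OCc6ccccc6)cc5OCc6ccccc6)[C@@H](c5ccc(OCc6ccccc6)cc5)OC4(O)c4ccc(OCc6ccccc6)cc4OCc6ccccc6)c2OCc6ccccc6)O[C@H](c2ccc(OCc6ccccc6)cc2)[C@@H](O)C3)C(O)(c2ccc(OCc6ccccc6)cc2OCc6ccccc6)O[C@@H]1c1ccc(OCc6ccccc6)cc1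

F0 | step 8 | none | none
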